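**Plan**

Retrosynthesis: the five benzyl ethers are removed first. The C2–C3 bond shared by the pyranone ring and the dihydrofuran ring is then cut, opening both rings to a nine-membered dibenzo-1,3-dioxonine with a diazo group at C3 and an acetal C–H at C2. The two acetal C–O bonds (O1–C2, O7''–C2), the C3–C8'' bond (ketone α-arylation) and the chroman O1''–C2'' bond (Mitsunobu) follow.
Forward: the chroman is built first (aldol condensation, transfer hydrogenation, Mitsunobu closure), C8'' is joined to the acetophenone carbon, the diazo group is installed and the nine-membered benzylidene acetal is closed. One transannular C–H alkylation then closes the pyranone and dihydrofuran rings together, and hydrogenolysis ends the route.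
Enabling feature: C2 bears two aryl oxygens (O1, O7'') and a 4-oxygenated phenyl group. At the aldehyde oxidation level its C–H is therefore the weakest, most hydridic C–H of the molecule, and it lies 1,5 and 1,6 to C3, which sits between the C4 carbonyl and the C8'' arene and is a natural carbene (diazo) position.
Stereochemistry: C2'' comes from catalyst-controlled asymmetric transfer hydrogenation followed by SN2 inversion; C3 from the chiral cobalt porphyrin in the radical C–C bond formation; C2 from the enforced cis fusion of the 6/5 ring pair.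

Key step: step 13

Remark: locants follow flavonoid usage. The chromanone unit is O1, C2 (ketal carbon), C3, C4 (C=O), C4a–C8a; the chroman unit is double-primed (O1'', C2'', C5'', C7'', C8''), and systematic names of intermediates keep the chroman's own locants. The target is then (2S,3S,2''R). The antipode of the porphyrin catalyst that gives 2S,3S is assumed to be fixed by a pilot run on both antipodes.

**Route**

Step 1
Reactants: 1 2,4,6-trihydroxybenzaldehyde
Product: 2 2,6-dihydroxy-4-(methoxymethoxy)benzaldehyde
Conditions: MOMCl (1.0 equiv), iPr2NEt, THF, −20 to 0 °C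
Reagents that add atoms: chloromethyl methyl ether, COCCl
Why: Williamson-type O-alkylation: the 4-OH, para to the formyl group, is the most acidic hydroxyl and the only one not held in a hydrogen bond to the carbonyl oxygen, so one equivalent of the chloride should alkylate it selectively.

Step 2
Reactants: 2 2,6-dihydroxy-4-(methoxymethoxy)benzaldehyde
Product: 3 2-(benzyloxy)-6-hydroxy-4-(methoxymethoxy)benzaldehyde
Conditions: BnBr (1.0 equiv), K2CO3, acetone, rt
Reagents that add atoms: benzyl bromide, BrCc1ccccc1
Why: Williamson ether synthesis: the two remaining hydroxyls are equivalent and chelated to the aldehyde, and after the first benzylation the last hydroxyl is held in a single, stronger hydrogen bond, so one equivalent of bromide should stop at the mono-ether.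

Step 3
Reactants: 3 2-(benzyloxy)-6-hydroxy-4-(methoxymethoxy)benzaldehyde; 4 1-[4-(benzyloxy)phenyl]ethanone
Product: 5 (E)-3-[2-(benzyloxy)-6-hydroxy-4-(methoxymethoxy)phenyl]-1-[4-(benzyloxy)phenyl]prop-2-en-1-one
Conditions: KOH (50% aq.), EtOH, rt
Reagents that add atoms: none
Why: Claisen–Schmidt aldol condensation: the enolate of 4 adds to the non-enolisable aldehyde and dehydration gives the conjugated E-enone, the MOM and benzyl ethers being stable to hydroxide.

Step 4
Reactants: 5 (E)-3-[2-(benzyloxy)-6-hydroxy-4-(methoxymethoxy)phenyl]-1-[4-(benzyloxy)phenyl]prop-2-en-1-one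
Product: 7 3-(benzyloxy)-2-[(3S)-3-[4-(benzyloxy)phenyl]-3-hydroxypropyl]-5-(methoxymethoxy)phenol, via saturated ketone 6 (not isolated)
Conditions: RuCl[(S,S)-TsDPEN](p-cymene) (2 mol %), HCO2H/Et3N (5:2), EtOAc, 40 °C
Reagents that add atoms: none
Why: Noyori asymmetric transfer hydrogenation: the ruthenium hydride first reduces the enone C=C in conjugate fashion to ketone 6 and then reduces the aryl ketone through the six-membered metal–ligand transition state, in which the (S,S)-ligand should direct hydride to the face that gives the (S)-carbinol, as for other aryl alkyl ketones.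

Step 5
Reactants: 7 3-(benzyloxy)-2-[(3S)-3-[4-(benzyloxy)phenyl]-3-hydroxypropyl]-5-(methoxymethoxy)phenol
Product: 8 (2R)-5-(benzyloxy)-2-[4-(benzyloxy)phenyl]-7-(methoxymethoxy)chromane
Conditions: PPh3, DIAD, toluene, 0 °C
Reagents that add atoms: none
Why: Intramolecular Mitsunobu etherification: the ortho phenol displaces the phosphonium-activated benzylic oxygen in an SN2 6-exo-tet closure with inversion, turning the (S)-carbinol into the (2R)-chroman, and the non-polar solvent and low temperature are chosen to suppress ionisation of the electron-rich benzylic centre.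

Step 6
Reactants: 8 (2R)-5-(benzyloxy)-2-[4-(benzyloxy)phenyl]-7-(methoxymethoxy)chromane
Product: 9 (2R)-5-(benzyloxy)-2-[4-(benzyloxy)phenyl]-8-bromo-7-(methoxymethoxy)chromane
Conditions: NBS (1.0 equiv), CH2Cl2, −78 to 0 °C
Reagents that add atoms: N-bromosuccinimide, O=C1CCC(=O)N1Br
Why: Electrophilic aromatic bromination: C8, between the ring oxygen and the 7-O-MOM group and para to the 5-benzyloxy group, is the more nucleophilic and less hindered of the two free positions of a 5,7-dioxygenated chroman (the same preference as in benzylated catechins), so one equivalent of NBS should brominate there.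

Step 7
Reactants: 10 1-[2,4-bis(benzyloxy)-6-hydroxyphenyl]ethanone
Product: 11 1-[2,4-bis(benzyloxy)-6-(methoxymethoxy)phenyl]ethanone
Conditions: NaH, MOMCl, DMF, 0 °C to rt
Reagents that add atoms: chloromethyl methyl ether, COCCl
Why: Williamson-type O-alkylation: sodium hydride is needed to break the strong chelate of the ortho-hydroxy ketone, and the resulting phenoxide is alkylated on oxygen by the reactive chloromethyl ether.

Step 8
Reactants: 9 (2R)-5-(benzyloxy)-2-[4-(benzyloxy)phenyl]-8-bromo-7-(methoxymethoxy)chromane; 11 1-[2,4-bis(benzyloxy)-6-(methoxymethoxy)phenyl]ethanone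
Product: 12 1-[2,4-bis(benzyloxy)-6-(methoxymethoxy)phenyl]-2-[(2R)-5-(benzyloxy)-2-[4-(benzyloxy)phenyl]-7-(methoxymethoxy)chroman-8-yl]ethanone
Conditions: Pd2(dba)3 (2.5 mol %), XPhos (6 mol %), NaOtBu (2.2 equiv), toluene, 80 °C
Reagents that add atoms: none
Why: Palladium-catalysed α-arylation of a ketone enolate (Buchwald–Hartwig type): the methyl ketone cannot self-condense because both ortho positions are substituted, the bulky biaryl phosphine allows oxidative addition and reductive elimination at the doubly ortho-oxygenated bromide, and the more acidic product rests as its hindered enolate and is not arylated again; the chroman stereocentre is not involved.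

Step 9
Reactants: 12 1-[2,4-bis(benzyloxy)-6-(methoxymethoxy)phenyl]-2-[(2R)-5-(benzyloxy)-2-[4-(benzyloxy)phenyl]-7-(methoxymethoxy)chroman-8-yl]ethanone
Product: 13 1-[2,4-bis(benzyloxy)-6-(triethylsilyloxy)phenyl]-2-[(2R)-5-(benzyloxy)-2-[4-(benzyloxy)phenyl]-7-(triethylsilyloxy)chroman-8-yl]ethanone
Conditions: TESOTf (4 equiv), 2,2'-bipyridyl (6 equiv), CH2Cl2, 0 °C to rt; aq. NaHCO3 work-up
Reagents that add atoms: triethylsilyl trifluoromethanesulfonate, CC[Si](CC)(CC)OS(=O)(=O)C(F)(F)F
Why: Silyl triflate/2,2'-bipyridyl exchange of aromatic MOM ethers, which should turn aryl MOM ethers directly into aryl triethylsilyl ethers under buffered, non-protic conditions, so that both phenols become fluoride-labile without exposing the ortho-oxybenzyl ketone, the chroman or the benzyl ethers to acid.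

Step 10
Reactants: 13 1-[2,4-bis(benzyloxy)-6-(triethylsilyloxy)phenyl]-2-[(2R)-5-(benzyloxy)-2-[4-(benzyloxy)phenyl]-7-(triethylsilyloxy)chroman-8-yl]ethanone
Product: 14 1-[2,4-bis(benzyloxy)-6-(triethylsilyloxy)phenyl]-2-[(2R)-5-(benzyloxy)-2-[4-(benzyloxy)phenyl]-7-(triethylsilyloxy)chroman-8-yl]-2-diazoethanone
Conditions: p-ABSA (1.5 equiv), DBU (2 equiv), MeCN, 0 °C to rt
Reagents that add atoms: 4-acetamidobenzenesulfonyl azide, CC(=O)Nc1ccc(cc1)S(=O)(=O)N=[N+]=[N-]
Why: Regitz diazo transfer: the benzylic ketone is acidic enough for DBU, its enolate attacks the terminal nitrogen of the sulfonyl azide and the triazene collapses to the α-aryl-α-diazo ketone and the sulfonamide, while the silyl ethers keep the electron-rich phenols from reacting with the azide.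

Step 11
Reactants: 15 4-(benzyloxy)benzaldehyde
Product: 16 1-(benzyloxy)-4-(dichloromethyl)benzene
Conditions: SOCl2 (1.5 equiv), DMF (5 mol %), CH2Cl2, 40 °C; volatiles removed, used crude
Reagents that add atoms: thionyl chloride, O=S(Cl)Cl
Why: Deoxygenative gem-dichlorination of an aromatic aldehyde with thionyl chloride under DMF (Vilsmeier-type) catalysis, which is favoured by the electron-rich aryl group and leaves the benzyl ether intact.

Step 12
Reactants: 14 1-[2,4-bis(benzyloxy)-6-(triethylsilyloxy)phenyl]-2-[(2R)-5-(benzyloxy)-2-[4-(benzyloxy)phenyl]-7-(triethylsilyloxy)chroman-8-yl]-2-diazoethanone; 16 1-(benzyloxy)-4-(dichloromethyl)benzene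
Product: 17 3-diazo-2,3-seco-pentabenzyl ketal (nine-membered dibenzo-1,3-dioxonine; C2 an acetal CH as both epimers; 2''R)
Conditions: CsF (4 equiv), DMF (2 mM in 14), 16 (1.1 equiv) added by syringe pump, rt
Reagents that add atoms: none
Why: Fluoride strips both silyl groups and the two caesium phenoxides displace the two chlorides of 16 in a double Williamson-type acetal synthesis (the second displacement intramolecular, on the very reactive α-chloro ether), favoured by high dilution and by the two rigid arene walls of the forming nine-membered ring, while the diazo group keeps C3 from acting as a carbon nucleophile (an enolisable C3 would be C-alkylated to a five- or six-membered ring); the acetal carbon forms as a mixture of epimers that the next step is designed to erase.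

Step 13
Reactants: 17 3-diazo-2,3-seco-pentabenzyl ketal (nine-membered dibenzo-1,3-dioxonine; C2 an acetal CH as both epimers; 2''R)
Product: 18 penta-O-benzyl ether of the target (2S,3S,2''R)
Conditions: Co(3,5-DitBu-ChenPhyrin) (5 mol %, antipode matched to 2S,3S), toluene (5 mM), 40 °C, argon
Reagents that add atoms: none
Why: Proposed new method: the divalent cobalt porphyrin should take up diazo ketone 17 with loss of dinitrogen to give a trivalent-cobalt-bound carbon radical at C3 (between the acyl carbon C4 and the arene carbon C8''), which abstracts the acetal hydrogen on C2 across the nine-membered ring (1,5 through O7''–C7''–C8'' and 1,6 through O1–C8a–C4a–C4); the resulting flat radical at C2, stabilised by O1, O7'' and the 4-benzyloxyphenyl ring, then substitutes cobalt at C3 to form the C2–C3 bond and return the catalyst. The closest known reaction types are cobalt-porphyrin metalloradical 1,5-C–H alkylations of α-oxy C–H bonds by diazo compounds (diazo ketones included) that give five-membered rings, the enantioconvergent radical functionalisation of racemic tertiary C–H bonds with the same catalyst family, and dirhodium carbenoid C–H insertion into ortho-alkoxy groups that gives 2,3-dihydrobenzofurans; the acetal C–H donor and the transannular setting are new. One bond closes two rings: the dihydrofuran ring by a 5-exo-tet radical substitution and the pyranone ring by the matching 6-exo-tet closure, so that the nine-membered dioxonine contracts to the cis-fused 6/5 ketal. C3 should be set by the chiral cavity of the porphyrin, which decides the face of the cobalt-bound carbon that C2 attacks, and C2 follows because only the cis ring fusion is geometrically possible; the flat C2 radical erases the acetal configuration, so both epimers of 17 should converge on the (2S,3S) product under catalyst control, independent of the remote C2'' centre. The step needs hydrogen abstraction from the acetal C–H only and no two-electron carbenoid chemistry: the ring holds this C–H next to C3, whereas the chroman C2''–H is locked anti to C8'' by the pyran ring and the 5-O-benzyl methylene lies on the far side of the carbonyl, and a radical carbene (unlike an electrophilic rhodium carbenoid) should not be diverted into oxonium ylide formation at O1 followed by a Stevens shift to a spiro-benzofuranone.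

Step 14
Reactants: 18 penta-O-benzyl ether of the target (2S,3S,2''R)
Product: 19 target (2S,3S,2''R)-ketal CNP0179743.1
Conditions: H2 (1 atm), Pd(OH)2/C, EtOAc/MeOH (1:1), rt
Reagents that add atoms: none
Why: Catalytic hydrogenolysis of the five aryl benzyl ethers: aryl O–benzyl bonds should cleave much faster than the cyclic benzylic C–O bonds of the chroman and of the diaryl ketal (as in the debenzylation of A-type proanthocyanidin ketals), and the neutral conditions avoid acid- or base-induced opening of the ketal, so no stereocentre is touched.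

**Compound list**

1 | 2,4,6-trihydroxybenzaldehyde | O=Cc1c(O)cc(O)cc1O | starting material
2 | 2,6-dihydroxy-4-(methoxymethoxy)benzaldehyde | O=Cc1c(O)cc(OCOC)cc1O | intermediate
3 | 2-(benzyloxy)-6-hydroxy-4-(methoxymethoxy)benzaldehyde | O=Cc1c(O)cc(OCOC)cc1OCc1ccccc1 | intermediate
4 | 1-[4-(benzyloxy)phenyl]ethanone | CC(=O)c1ccc(OCc2ccccc2)cc1 | starting material
5 | (E)-3-[2-(benzyloxy)-6-hydroxy-4-(methoxymethoxy)phenyl]-1-[4-(benzyloxy)phenyl]prop-2-en-1-one | O=C(/C=C/c1c(O)cc(OCOC)cc1OCc1ccccc1)c1ccc(OCc2ccccc2)cc1 | intermediate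
6 | saturated ketone, 3-[2-(benzyloxy)-6-hydroxy-4-(methoxymethoxy)phenyl]-1-[4-(benzyloxy)phenyl]propan-1-one (not isolated) | O=C(CCc1c(O)cc(OCOC)cc1OCc1ccccc1)c1ccc(OCc2ccccc2)cc1 | intermediate
7 | 3-(benzyloxy)-2-[(3S)-3-[4-(benzyloxy)phenyl]-3-hydroxypropyl]-5-(methoxymethoxy)phenol | O[C@@H](CCc1c(O)cc(OCOC)cc1OCc1ccccc1)c1ccc(OCc2ccccc2)cc1 | intermediate
8 | (2R)-5-(benzyloxy)-2-[4-(benzyloxy)phenyl]-7-(methoxymethoxy)chromane | COCOc1cc(OCc2ccccc2)c2c(c1)O[C@@H](c1ccc(OCc3ccccc3)cc1)CC2 | intermediate
9 | (2R)-5-(benzyloxy)-2-[4-(benzyloxy)phenyl]-8-bromo-7-(methoxymethoxy)chromane | COCOc1cc(OCc2ccccc2)c2c(c1Br)O[C@@H](c1ccc(OCc3ccccc3)cc1)CC2 | intermediate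
10 | 1-[2,4-bis(benzyloxy)-6-hydroxyphenyl]ethanone | CC(=O)c1c(O)cc(OCc2ccccc2)cc1OCc1ccccc1 | starting material
11 | 1-[2,4-bis(benzyloxy)-6-(methoxymethoxy)phenyl]ethanone | CC(=O)c1c(OCOC)cc(OCc2ccccc2)cc1OCc1ccccc1 | intermediate
12 | 1-[2,4-bis(benzyloxy)-6-(methoxymethoxy)phenyl]-2-[(2R)-5-(benzyloxy)-2-[4-(benzyloxy)phenyl]-7-(methoxymethoxy)chroman-8-yl]ethanone | COCOc1cc(OCc2ccccc2)c2c(c1CC(=O)c1c(OCOC)cc(OCc3ccccc3)cc1OCc1ccccc1)O[C@@H](c1ccc(OCc3ccccc3)cc1)CC2 | intermediate
13 | 1-[2,4-bis(benzyloxy)-6-(triethylsilyloxy)phenyl]-2-[(2R)-5-(benzyloxy)-2-[4-(benzyloxy)phenyl]-7-(triethylsilyloxy)chroman-8-yl]ethanone | CC[Si](CC)(CC)Oc1cc(OCc2ccccc2)c2c(c1CC(=O)c1c(O[Si](CC)(CC)CC)cc(OCc3ccccc3)cc1OCc1ccccc1)O[C@@H](c1ccc(OCc3ccccc3)cc1)CC2 | intermediate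
14 | 1-[2,4-bis(benzyloxy)-6-(triethylsilyloxy)phenyl]-2-[(2R)-5-(benzyloxy)-2-[4-(benzyloxy)phenyl]-7-(triethylsilyloxy)chroman-8-yl]-2-diazoethanone | CC[Si](CC)(CC)Oc1cc(OCc2ccccc2)c2c(c1C(=[N+]=[N-])C(=O)c1c(O[Si](CC)(CC)CC)cc(OCc3ccccc3)cc1OCc1ccccc1)O[C@@H](c1ccc(OCc3ccccc3)cc1)CC2 | intermediate
15 | 4-(benzyloxy)benzaldehyde | O=Cc1ccc(OCc2ccccc2)cc1 | starting material
16 | 1-(benzyloxy)-4-(dichloromethyl)benzene | ClC(Cl)c1ccc(OCc2ccccc2)cc1 | intermediate
17 | 3-diazo-2,3-seco-pentabenzyl ketal: nine-membered dibenzo-1,3-dioxonine in which O1 and O7'' are bridged by CH[4-(benzyloxy)phenyl] (C2, both epimers) and C3 is the diazo carbon between C4=O and C8''; 2''R | O=C1c2c(OCc5ccccc5)cc(OCc5ccccc5)cc2OC(c3ccc(OCc5ccccc5)cc3)Oc3cc(OCc5ccccc5)c4c(c3C1=[N+]=[N-])O[C@@H](c1ccc(OCc5ccccc5)cc1)CC4 | intermediate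
18 | penta-O-benzyl ether of the target (2S,3S,2''R), all five phenols as benzyl ethers | O=C1c2c(OCc5ccccc5)cc(OCc5ccccc5)cc2O[C@@]2(c3ccc(OCc5ccccc5)cc3)Oc3cc(OCc5ccccc5)c4c(c3[C@@H]12)O[C@@H](c1ccc(OCc5ccccc5)cc1)CC4 | intermediate
19 | target CNP0179743.1: (2S,3S)-5,7-dihydroxy-2-(4-hydroxyphenyl)chroman-4-one unit with C2 bonded to O7'' and C3 bonded to C8'' of (2''R)-5''-hydroxy-2''-(4-hydroxyphenyl)chroman | O=C1c2c(O)cc(O)cc2O[C@@]2(c3ccc(O)cc3)Oc3cc(O)c4c(c3[C@@H]12)O[C@@H](c1ccc(O)cc1)CC4 | target

**Step count and risks**

Total step count: 14. Longest linear sequence: 12 (steps 1–6, 8–10, 12–14).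

Steps most likely to fail:

1. Step 13 (Proposed new method). The hydrogen transfer and the C–C bond formation may follow each other faster than the nine-membered ring can turn the other face of the flat C2 radical towards C3; the acetal configuration would then be remembered and both cis-fused diastereomers would form. The hindered diazo carbon may also resist activation by the porphyrin. Fallback by known chemistry: set out from 17, separate the two acetal epimers by preparative HPLC and cyclise the (S)-acetal epimer of 17 F1 with Rh2(esp)2 (1 mol %) in CH2Cl2 at 0 °C. Dirhodium carbenoid C–H insertion next to oxygen is concerted and retains configuration at the C–H carbon, so F1 should give 18 stereospecifically, and the route is rejoined at 18. Stereocontrol then rests on the resolved acetal carbon and no longer on the catalyst.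

2. Step 12. Intermolecular acetal formation (oligomerisation) may outrun closure of the nine-membered ring. Fallback without a medium ring: set out from 14. CsF and 1-(benzyloxy)-4-[chloro(methoxy)methyl]benzene (1.0 equiv, DMF, 0 °C) should alkylate only the more nucleophilic chroman phenoxide and give the mixed methyl aryl acetal F2. Its freed acyl-ring phenol is silylated (TBSCl, imidazole, DMF) to the tert-butyldimethylsilyl ether F3. The cobalt porphyrin of step 13 then effects an ordinary 1,5-C–H alkylation at the acetal C–H and gives the 2-methoxy-2,3-dihydrobenzofuran ketal F4, with C3 set by the catalyst. TBAF/AcOH followed by PPTS (cat., CH2Cl2, 4 Å molecular sieves) exchanges the methoxy group for the acyl-ring phenol, the cis fusion following from C3, and the route is rejoined at 18.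

3. Step 8. Oxidative addition and reductive elimination at the doubly ortho-oxygenated bromide may be too slow, so that protodebromination and catalyst decomposition dominate. Fallback with reversed polarity: set out from 9 and 11. Bromine–lithium exchange of 9 (n-BuLi, THF, −78 °C), quenching with B(OiPr)3 and aqueous acid gives the boronic acid F5. Ketone 11 is converted through its silyl enol ether (LiHMDS, TMSCl; then NBS) into the α-bromo ketone F6. Suzuki–Miyaura coupling of F5 with F6 (Pd(OAc)2, P(o-tol)3, K3PO4, THF/H2O) should give 12, where the route is rejoined.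

Further compounds
F1 | step 13 | (S)-acetal epimer of 17 (2''R) | O=C1c2c(OCc5ccccc5)cc(OCc5ccccc5)cc2O[C@@H](c3ccc(OCc5ccccc5)cc3)Oc3cc(OCc5ccccc5)c4c(c3C1=[N+]=[N-])O[C@@H](c1ccc(OCc5ccccc5)cc1)CC4
F2 | step 12 | mixed methyl aryl acetal: 1-[2,4-bis(benzyloxy)-6-hydroxyphenyl]-2-diazo-2-[(2R)-5-(benzyloxy)-2-[4-(benzyloxy)phenyl]-7-{[4-(benzyloxy)phenyl](methoxy)methoxy}chroman-8-yl]ethanone (acetal epimers) | O=C(C(=[N+]=[N-])c1c(OC(OC)c2ccc(OCc5ccccc5)cc2)cc(OCc5ccccc5)c2c1O[C@@H](c1ccc(OCc5ccccc5)cc1)CC2)c1c(O)cc(OCc5ccccc5)cc1OCc1ccccc1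
F3 | step 12 | tert-butyldimethylsilyl ether of F2 at the acyl-ring phenol | O=C(C(=[N+]=[N-])c1c(OC(OC)c2ccc(OCc5ccccc5)cc2)cc(OCc5ccccc5)c2c1O[C@@H](c1ccc(OCc5ccccc5)cc1)CC2)c1c(O[Si](C)(C)C(C)(C)C)cc(OCc5ccccc5)cc1OCc1ccccc1
F4 | step 12 | 2-methoxy-2,3-dihydrobenzofuran ketal: (3S)-3-aroyl-2-methoxy-2-[4-(benzyloxy)phenyl]dihydrofuran ring fused at C7''–C8'' of the (2''R)-chroman, C2 as both epimers, acyl-ring phenol as TBS ether | O=C([C@@H]1c2c(cc(OCc5ccccc5)c3c2O[C@@H](c2ccc(OCc5ccccc5)cc2)CC3)OC1(OC)c1ccc(OCc5ccccc5)cc1)c1c(O[Si](C)(C)C(C)(C)C)cc(OCc5ccccc5)cc1OCc1ccccc1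
F5 | step 8 | [(2R)-5-(benzyloxy)-2-[4-(benzyloxy)phenyl]-7-(methoxymethoxy)chroman-8-yl]boronic acid | COCOc1cc(OCc2ccccc2)c2c(c1B(O)O)O[C@@H](c1ccc(OCc3ccccc3)cc1)CC2
F6 | step 8 | 1-[2,4-bis(benzyloxy)-6-(methoxymethoxy)phenyl]-2-bromoethanone | BrCC(=O)c1c(OCOC)cc(OCc2ccccc2)cc1OCc1ccccc1
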